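**Retrosynthetic overview**
1. 18 ⇒ hydration of a terminal alkyne (the methyl ketone C=O is formed last) and, as the key union, the ester C–O bond between the C4–OH of 11 and the O-silylated (Z)-alkynoic acid 14.
2. 11 ⇒ enol-lactone C–O bond by Au-catalysed 5-exo-dig cycloisomerisation of the (E)-hydroxy-alkynoic acid 10. This γ-methylene lactone is the only ring and is closed before the union.
3. 10 and 14 ⇒ geometry-retentive Negishi tridecylation of the (E)- and (Z)-β-iodoacrylates 6 and 12 with one stock of tridecylzinc bromide 8; 6 comes from 5 by iodine-catalysed Z→E isomerisation.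
4. 5 ⇒ one enantioselective three-component iodo-aldol (methyl propiolate, 3-(trimethylsilyl)propynal, TMSI) that sets the single carbinol configuration used in both halves.

Assumption: the (S)-catalyst of step 1 is taken to give Si-face attack on aldehyde 2 (checked by Mosher analysis; otherwise its enantiomer is used), and 5 is split about 1:1 between steps 2 and 7.

**Step 1**
Reactants: 1 methyl propiolate; 2 3-(trimethylsilyl)prop-2-ynal
Product: 5 methyl (2Z)-2-[(1R)-1-hydroxy-3-(trimethylsilyl)prop-2-yn-1-yl]-3-iodoprop-2-enoate, via 1-iodo-3-methoxy-3-(trimethylsilyloxy)propa-1,2-diene 3 (not isolated), via methyl (2Z)-3-iodo-2-[(1R)-3-(trimethylsilyl)-1-(trimethylsilyloxy)prop-2-yn-1-yl]prop-2-enoate 4 (not isolated)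
Conditions: TMSI (1.5 equiv), (S)-o-tolyl-CBS-oxazaborolidinium triflimide (20 mol %), CH2Cl2, −78 °C; then 1 M HCl, THF, 0 °C
Reagents that add atoms: iodotrimethylsilane, C[Si](C)(C)I
Why: Proposed new method: an enantioselective β-iodo-aldol (iodo-Morita–Baylis–Hillman) coupling extended to a C-silylated 2-ynal, in which TMSI adds iodide 1,4 to 1 to give the iodoallenyl silyl ketene acetal 3, the cationic boron Lewis acid binds the formyl group of 2, and 3 attacks the Si face through its central carbon anti to iodine, so that iodine ends cis to the ester (Z) and the carbinol centre is set before silyl transfer gives 4; the closest known reaction is the oxazaborolidinium/TMSI three-component coupling of propiolates with aryl and alkyl aldehydes, which has not been shown for ynals (here the C-silyl group should block competing iodide addition to the ynal).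

**Step 2**
Reactants: 5 methyl (2Z)-2-[(1R)-1-hydroxy-3-(trimethylsilyl)prop-2-yn-1-yl]-3-iodoprop-2-enoate
Product: 6 methyl (2E)-2-[(1R)-1-hydroxy-3-(trimethylsilyl)prop-2-yn-1-yl]-3-iodoprop-2-enoate
Conditions: I2 (5 mol %), CH2Cl2, white LED, 23 °C; residual 5 separated and recycled
Reagents that add atoms: none
Why: Iodine atoms add reversibly to the β-iodoacrylate double bond, so the vinyl iodide equilibrates to the more stable E isomer (iodine trans to the ester) without touching the carbinol centre (radical Z→E isomerisation of a vinyl iodide).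

**Step 3**
Reactants: 7 1-bromotridecane
Product: 8 tridecylzinc bromide (LiCl-complexed stock solution in THF, decanted from excess zinc, titrated with iodine and kept under argon)
Conditions: Zn dust (1.5 equiv), LiCl (1.0 equiv), THF, 50 °C
Reagents that add atoms: zinc, [Zn]
Why: LiCl-promoted direct oxidative insertion of zinc into a primary alkyl bromide gives a storable alkylzinc halide solution, made once in the amount needed for both cross-couplings (steps 4 and 8).

**Step 4**
Reactants: 6 methyl (2E)-2-[(1R)-1-hydroxy-3-(trimethylsilyl)prop-2-yn-1-yl]-3-iodoprop-2-enoate; 8 tridecylzinc bromide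
Product: 9 methyl (2E)-2-[(1S)-1-hydroxy-3-(trimethylsilyl)prop-2-yn-1-yl]hexadec-2-enoate
Conditions: 8 (2.5 equiv, THF stock solution), PdCl2(Amphos)2 (2 mol %), N-methylimidazole, THF, 23 °C
Reagents that add atoms: none
Why: Negishi sp2–sp3 cross-coupling keeps the vinyl iodide geometry, so the tridecyl chain ends trans to the ester (E unit); the free hydroxyl only consumes extra organozinc, and the descriptor changes to S only through the CIP order.

**Step 5**
Reactants: 9 methyl (2E)-2-[(1S)-1-hydroxy-3-(trimethylsilyl)prop-2-yn-1-yl]hexadec-2-enoate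
Product: 10 (2E)-2-[(1R)-1-hydroxyprop-2-yn-1-yl]hexadec-2-enoic acid
Conditions: LiOH·H2O (5 equiv), THF/MeOH/H2O 3:1:1, 23 °C; then 1 M HCl to pH 3
Reagents that add atoms: lithium hydroxide, [Li+].[OH-]
Why: Saponification of the methyl ester and hydroxide-induced protodesilylation of the C-silyl alkyne occur in one operation, and the carbinol centre is untouched (R only through the CIP order).

**Step 6**
Reactants: 10 (2E)-2-[(1R)-1-hydroxyprop-2-yn-1-yl]hexadec-2-enoic acid
Product: 11 (3E,4S)-4-hydroxy-5-methylidene-3-tetradecylideneoxolan-2-one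
Conditions: AuCl (5 mol %), K2CO3 (10 mol %), MeCN, 23 °C
Reagents that add atoms: none
Why: Gold(I)-catalysed 5-exo-dig cycloisomerisation of a 4-pentynoic acid forms the enol-lactone C–O bond and the exocyclic methylene, with the E alkene and C4 carried over unchanged.

**Step 7**
Reactants: 5 methyl (2Z)-2-[(1R)-1-hydroxy-3-(trimethylsilyl)prop-2-yn-1-yl]-3-iodoprop-2-enoate
Product: 12 methyl (2Z)-3-iodo-2-[(1R)-1-(triethylsilyloxy)-3-(trimethylsilyl)prop-2-yn-1-yl]prop-2-enoate
Conditions: TESOTf (1.2 equiv), 2,6-lutidine, CH2Cl2, −78 °C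
Reagents that add atoms: triethylsilyl trifluoromethanesulfonate, CC[Si](CC)(CC)OS(=O)(=O)C(F)(F)F
Why: Silylation masks the only competing nucleophile of the Z half before its carboxyl group is activated (silyl ether protection).

**Step 8**
Reactants: 12 methyl (2Z)-3-iodo-2-[(1R)-1-(triethylsilyloxy)-3-(trimethylsilyl)prop-2-yn-1-yl]prop-2-enoate; 8 tridecylzinc bromide
Product: 13 methyl (2Z)-2-[(1S)-1-(triethylsilyloxy)-3-(trimethylsilyl)prop-2-yn-1-yl]hexadec-2-enoate
Conditions: 8 (1.5 equiv, THF stock solution), PdCl2(Amphos)2 (2 mol %), N-methylimidazole, THF, 23 °C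
Reagents that add atoms: none
Why: The same geometry-retentive Negishi coupling on the Z iodide places the tridecyl chain cis to the ester (Z unit).

**Step 9**
Reactants: 13 methyl (2Z)-2-[(1S)-1-(triethylsilyloxy)-3-(trimethylsilyl)prop-2-yn-1-yl]hexadec-2-enoate
Product: 14 (2Z)-2-[(1R)-1-(triethylsilyloxy)prop-2-yn-1-yl]hexadec-2-enoic acid
Conditions: LiOH·H2O (5 equiv), THF/MeOH/H2O 3:1:1, 23 °C; then 1 M HCl to pH 4 at 0 °C
Reagents that add atoms: lithium hydroxide, [Li+].[OH-]
Why: Saponification with C-desilylation as in step 5, with the secondary TES ether expected to survive mild aqueous base and a brief pH 4 work-up.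

**Step 10**
Reactants: 14 (2Z)-2-[(1R)-1-(triethylsilyloxy)prop-2-yn-1-yl]hexadec-2-enoic acid; 11 (3E,4S)-4-hydroxy-5-methylidene-3-tetradecylideneoxolan-2-one
Product: 16 (3E,4S)-5-methylidene-2-oxo-3-tetradecylideneoxolan-4-yl (2Z)-2-[(1R)-1-(triethylsilyloxy)prop-2-yn-1-yl]hexadec-2-enoate, via (2Z)-2-[(1R)-1-(triethylsilyloxy)prop-2-yn-1-yl]hexadec-2-enoic 2,4,6-trichlorobenzoic anhydride 15 (not isolated)
Conditions: 2,4,6-trichlorobenzoyl chloride (1.1 equiv), Et3N, toluene, 23 °C; filter; then 11 (1.0 equiv), toluene, 70 °C, no DMAP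
Reagents that add atoms: none
Why: Yamaguchi mixed-anhydride esterification run without DMAP (the protocol used for angelate-type Z acids) acylates the lactone hydroxyl at the less shielded carbonyl of 15 and avoids nucleophile-induced Z→E isomerisation; no stereocentre is touched, and any minor enantiomer of either half ends in a separable diastereomer.

**Step 11**
Reactants: 16 (3E,4S)-5-methylidene-2-oxo-3-tetradecylideneoxolan-4-yl (2Z)-2-[(1R)-1-(triethylsilyloxy)prop-2-yn-1-yl]hexadec-2-enoate
Product: 18 (3E,4S)-5-methylidene-2-oxo-3-tetradecylideneoxolan-4-yl (2Z)-2-[(1S)-1-hydroxy-2-oxopropyl]hexadec-2-enoate (CNP0377581.1), via (3E,4S)-5-methylidene-2-oxo-3-tetradecylideneoxolan-4-yl (2Z)-2-[(1S)-2-oxo-1-(triethylsilyloxy)propyl]hexadec-2-enoate 17 (not isolated)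
Conditions: (JohnPhos)Au(MeCN)SbF6 (3 mol %), H2O (5 equiv), 1,4-dioxane, 23 °C; then HF·pyridine, THF, 0 °C
Reagents that add atoms: water, O
Why: Gold(I) activates the terminal alkyne, the neighbouring ester carbonyl adds 5-exo-dig, and water opens the resulting oxocarbenium to give the methyl ketone with Markovnikov regiochemistry (anchimerically assisted alkyne hydration), after which HF·pyridine removes the TES group; the enol lactone carries no alkyne and is not activated.

**Compound list**
1 | methyl propiolate | C#CC(=O)OC | starting material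
2 | 3-(trimethylsilyl)prop-2-ynal | C[Si](C)(C)C#CC=O | starting material
3 | 1-iodo-3-methoxy-3-(trimethylsilyloxy)propa-1,2-diene | COC(O[Si](C)(C)C)=C=CI | intermediate
4 | methyl (2Z)-3-iodo-2-[(1R)-3-(trimethylsilyl)-1-(trimethylsilyloxy)prop-2-yn-1-yl]prop-2-enoate | COC(=O)/C(=C\I)[C@H](O[Si](C)(C)C)C#C[Si](C)(C)C | intermediate
5 | methyl (2Z)-2-[(1R)-1-hydroxy-3-(trimethylsilyl)prop-2-yn-1-yl]-3-iodoprop-2-enoate | COC(=O)/C(=C\I)[C@H](O)C#C[Si](C)(C)C | intermediate
6 | methyl (2E)-2-[(1R)-1-hydroxy-3-(trimethylsilyl)prop-2-yn-1-yl]-3-iodoprop-2-enoate | COC(=O)/C(=C/I)[C@H](O)C#C[Si](C)(C)C | intermediate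
7 | 1-bromotridecane | CCCCCCCCCCCCCBr | starting material
8 | tridecylzinc bromide | CCCCCCCCCCCCC[Zn]Br | intermediate
9 | methyl (2E)-2-[(1S)-1-hydroxy-3-(trimethylsilyl)prop-2-yn-1-yl]hexadec-2-enoate | COC(=O)/C(=C/CCCCCCCCCCCCC)[C@H](O)C#C[Si](C)(C)C | intermediate
10 | (2E)-2-[(1R)-1-hydroxyprop-2-yn-1-yl]hexadec-2-enoic acid | OC(=O)/C(=C/CCCCCCCCCCCCC)[C@H](O)C#C | intermediate
11 | (3E,4S)-4-hydroxy-5-methylidene-3-tetradecylideneoxolan-2-one | C=C1OC(=O)/C(=C/CCCCCCCCCCCCC)[C@@H]1O | intermediate
12 | methyl (2Z)-3-iodo-2-[(1R)-1-(triethylsilyloxy)-3-(trimethylsilyl)prop-2-yn-1-yl]prop-2-enoate | COC(=O)/C(=C\I)[C@H](O[Si](CC)(CC)CC)C#C[Si](C)(C)C | intermediate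
13 | methyl (2Z)-2-[(1S)-1-(triethylsilyloxy)-3-(trimethylsilyl)prop-2-yn-1-yl]hexadec-2-enoate | COC(=O)/C(=C\CCCCCCCCCCCCC)[C@H](O[Si](CC)(CC)CC)C#C[Si](C)(C)C | intermediate
14 | (2Z)-2-[(1R)-1-(triethylsilyloxy)prop-2-yn-1-yl]hexadec-2-enoic acid | OC(=O)/C(=C\CCCCCCCCCCCCC)[C@H](O[Si](CC)(CC)CC)C#C | intermediate
15 | (2Z)-2-[(1R)-1-(triethylsilyloxy)prop-2-yn-1-yl]hexadec-2-enoic 2,4,6-trichlorobenzoic anhydride | O=C(OC(=O)c1c(Cl)cc(Cl)cc1Cl)/C(=C\CCCCCCCCCCCCC)[C@H](O[Si](CC)(CC)CC)C#C | intermediate
16 | (3E,4S)-5-methylidene-2-oxo-3-tetradecylideneoxolan-4-yl (2Z)-2-[(1R)-1-(triethylsilyloxy)prop-2-yn-1-yl]hexadec-2-enoate | C=C1OC(=O)/C(=C/CCCCCCCCCCCCC)[C@@H]1OC(=O)/C(=C\CCCCCCCCCCCCC)[C@H](O[Si](CC)(CC)CC)C#C | intermediate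
17 | (3E,4S)-5-methylidene-2-oxo-3-tetradecylideneoxolan-4-yl (2Z)-2-[(1S)-2-oxo-1-(triethylsilyloxy)propyl]hexadec-2-enoate | C=C1OC(=O)/C(=C/CCCCCCCCCCCCC)[C@@H]1OC(=O)/C(=C\CCCCCCCCCCCCC)[C@H](O[Si](CC)(CC)CC)C(C)=O | intermediate
18 | (3E,4S)-5-methylidene-2-oxo-3-tetradecylideneoxolan-4-yl (2Z)-2-[(1S)-1-hydroxy-2-oxopropyl]hexadec-2-enoate | C=C1OC(=O)/C(=C/CCCCCCCCCCCCC)[C@@H]1OC(=O)/C(=C\CCCCCCCCCCCCC)[C@H](O)C(C)=O | target

**Totals:** 11 steps; longest linear sequence 7 steps (1, 2, 4, 5, 6, 10, 11).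

**Steps most likely to fail**

Step 1 (the proposed new step): the ynal may give low ee, or TMSI may add to the ynal or ionise the propargylic silyl ether. The fallback uses known chemistry, sets out from 1 and 2 and comes back at 5. MgI2-mediated iodo-aldol coupling in CH2Cl2 at 0 °C gives the racemic Z iodo adduct F1. Dess–Martin oxidation gives the iodo-ynone F2. Reduction with (S)-Me-CBS and catecholborane in toluene at −78 °C (iodoalkenyl as the large group, silylalkynyl as the small one) returns 5.

Step 2: the Z/E equilibrium may be incomplete, or iodine and light may damage the allylic-propargylic alcohol.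

Step 10: two hindered partners react without DMAP, with a risk of no reaction or of Z→E erosion. The fallback changes the acyl donor, sets out from 14 (with 11) and comes back at 17. AuCl/K2CO3 cycloisomerisation of 14 gives the silyl-protected F3, an enol lactone whose alkene geometry is locked in the ring. Acyl transfer from F3 (3 equiv, to outcompete 11 acting as donor) to 11 with a neutral distannoxane catalyst in toluene at 50 °C opens the enol lactone and gives the keto ester 17 directly. HF·pyridine, as in step 11, then gives 18.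

**Further compounds**
F1 | step 1 | racemic methyl (2Z)-2-[1-hydroxy-3-(trimethylsilyl)prop-2-yn-1-yl]-3-iodoprop-2-enoate | COC(=O)/C(=C\I)C(O)C#C[Si](C)(C)C
F2 | step 1 | methyl (2Z)-3-iodo-2-[3-(trimethylsilyl)prop-2-ynoyl]prop-2-enoate | COC(=O)/C(=C\I)C(=O)C#C[Si](C)(C)C
F3 | step 10 | (3Z,4S)-5-methylidene-3-tetradecylidene-4-(triethylsilyloxy)oxolan-2-one | C=C1OC(=O)/C(=C\CCCCCCCCCCCCC)[C@@H]1O[Si](CC)(CC)CC
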